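Readings and results were computed for an exercise.

Alder stopped with 42.9% of its starting material left over, and I asked what it had run short of.

| setting | elm | alder | red | teal | violet | green |
|---|---|---|---|---|---|---|
| starting material | 0.40 M | 0.40 M | 0.40 M | 0.40 M | 0.40 M | 0.40 M |
| partner | 0.40 M | 0.40 M | 0.400 M | 0.400 M | 0.400 M | 0.400 M |
| precatalyst | 26 mM | 180 mM | 20 mM | 40 mM | 80 mM | 150 mM |
| remark | run made earlier | run made earlier |  |  |  |  |
| time |  |  | 3.0 min | 3.0 min | 3.0 min | 3.0 min |

| run | time / min | product / % | starting material / % |
|---|---|---|---|
| elm | 0.250 | 3.2 | 95.3 |
| elm | 0.417 | 6.1 | 91.4 |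
| elm | 0.833 | 16.8 | 81.1 |
| elm | 1.50 | 30.5 | 67.5 |
| elm | 3.00 | 55.5 | 42.7 |
| alder | 0.250 | 12.1 | 78.4 |
| alder | 0.833 | 47.3 | 49.1 |
| alder | 1.33 | 55.4 | 44.0 |
| alder | 2.00 | 57.4 | 43.1 |
| alder | 3.00 | 57.3 | 42.9 |

(readings scatter by 0.3 percentage points)

1. amount of product at the end, in percent of the starting material charged for red, teal, violet, green, in this order
2. how that number moves from the first to the last of them (hardly changes / rises, then falls / rises all the way / falls all the way / falls, then rises)

- the numbers in the tables scatter by 0.3 percentage points (one standard deviation)
- "hardly changes" means that all values lie within two and a half points (for a concentration: within two and a half percent of the largest)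

If each product took one partner, alder's 57.3% of product left 0.171 M of partner unaccounted for, against 180 mM of precatalyst, which is a share of 94.9% of c(precatalyst). Elm was still gaining 25 percentage points in its last 1.50 min as it came up to 55.5%, close below the 57.3% where alder had stalled. So I took alder's stop for a shortage of partner, and I set two amounts against each other.

The first was the ceiling. For green I reckoned 64.4%: this is the partner ceiling, c(partner) less that share of c(precatalyst), divided by c(starting material).

The second was the reach, the product the mean rate delivers in the time. I replaced each curve by a straight line. That line missed elm's reading at 1.50 min by 2.7 points, which I accepted. Alder's early line ran faster than elm's, so from these two runs I read the rate as going with c(precatalyst) to the power 0.580.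

Red's reach was 47.7% and teal's 71.2%, both under their ceilings. Violet's reach of 106% stood over its ceiling of 81.0%, and green's reach of 153% stood over its ceiling too. Taking the lower of the two amounts for each flask, my row rose, then fell.

The forecast said 52%, 56.3%, 57.3% and 57.3%, shape rises all the way, reading alder's stop as “a ceiling, probably an equilibrium, that the catalyst should not shift”.

The flask gave 46.8%, 70.2%, 77.5% and 63.4%, shape rises, then falls.

    partner + free catalyst ⇌ catalyst intermediate A (K = 7.20 L mol⁻¹, k = 0.320 L mol⁻¹ s⁻¹)
    starting material + catalyst intermediate A → catalyst intermediate B (k = 11.0 L mol⁻¹ s⁻¹)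
    catalyst intermediate B → free catalyst + product (k = 0.160 s⁻¹)
    partner + precatalyst → free catalyst + spent reagent (k = 0.410 L mol⁻¹ s⁻¹)

In green, the precatalyst step and the catalytic round ran together early: by 1.50 min spent reagent stood at 0.146 M, product at 60.6%, and partner, the limiting reagent, at 2.06% of its charge, and by 3.00 min product had crept to 63.4%, against my ceiling of 64.4%, with 0.0305% of partner's charge left. In violet, with my ceiling at 81.0%, the round was still running at 3.00 min, with 77.5% of product and 2.05% of partner's charge left, and at 30.0 min product stood at 80.0%.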